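**Plan**
- Numbering: lactone C1(=O)–C2(OH)(CH2Ar)–C3H–C4H2–O, with the carbinol carbon C7 (bearing the second aryl group) on C3.
- Enabling feature: the C2 hydroxyl and the C3 side-chain carbon C7 lie on the same face of the lactone ring, so O–C2–C3–C7 is four atoms of a 2-isoxazoline ring fused across C2–C3. N–O cleavage of that ring leaves exactly this hydroxyl and a C7 carbonyl.
- Cuts: C7–OH back to C7=N with the N–O bond restored; then C3–C7 and C2–O together (aryl nitrile oxide plus α-benzyl butenolide); then C2–CH2Ar (Negishi coupling) and the C4–O-menthyl acetal.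
- Forward: the lactone ring is made first (furfural photo-oxygenation, menthyl acetal), C2 is brominated and benzylated, and the isoxazoline ring closes in the cycloaddition. Then C4 acetal to CH2, N–O cleavage, C7 reduction and desilylation.
- Stereochemistry: the C4 acetal centre comes from (−)-menthol by crystallisation and sends the dipole to the opposite face, which fixes C2 and C3 (cis by suprafacial addition). C7 comes from transfer hydrogenation with an (R,R)-Ru catalyst.

Key step: step 10

Remark: the two phenols are carried as triisopropylsilyl ethers, which should outlast the aqueous acid of step 11 and the borohydride of step 12. Atom labels C1–C4 and C7 refer to the target numbering above.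

**Route**

Step 1
Reactants: 1 vanillin
Product: 2 3-methoxy-4-(triisopropylsilyloxy)benzaldehyde
Conditions: TIPSCl, imidazole, DMF, rt
Reagents that add atoms: triisopropylsilyl chloride, CC(C)[Si](Cl)(C(C)C)C(C)C
Why: Imidazole-assisted silylation of the phenol (nucleophilic substitution at silicon) is routine for vanillin, and the bulky silyl ether is chosen because it later resists aqueous acid and borohydride in alcohol.

Step 2
Reactants: 2 3-methoxy-4-(triisopropylsilyloxy)benzaldehyde
Product: 3 [3-methoxy-4-(triisopropylsilyloxy)phenyl]methanol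
Conditions: NaBH4, MeOH, 0 °C
Reagents that add atoms: none
Why: Chemoselective borohydride reduction of the aryl aldehyde to the benzylic alcohol should leave the aryl silyl ether untouched at 0 °C.

Step 3
Reactants: 3 [3-methoxy-4-(triisopropylsilyloxy)phenyl]methanol
Product: 4 4-(chloromethyl)-2-methoxy-1-(triisopropylsilyloxy)benzene
Conditions: SOCl2, pyridine, CH2Cl2, 0 °C
Reagents that add atoms: thionyl chloride, O=S(Cl)Cl
Why: Deoxychlorination through the chlorosulfite ester is facile at an electron-rich benzylic carbon, and pyridine takes up the HCl so that the silyl ether survives.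

Step 4
Reactants: 5 furfural
Product: 6 5-hydroxyfuran-2(5H)-one
Conditions: O2, hν (visible), methylene blue (cat.), MeOH, rt
Reagents that add atoms: oxygen, O=O
Why: Dye-sensitised singlet-oxygen [4+2] photo-oxygenation of the furan gives an endoperoxide that methanol solvolyses with loss of the formyl carbon as methyl formate, so the formyl-bearing furan carbon becomes the lactone carbonyl of the γ-hydroxybutenolide.

Step 5
Reactants: 6 5-hydroxyfuran-2(5H)-one; 7 (−)-menthol
Product: 8 (5R)-5-(l-menthyloxy)furan-2(5H)-one
Conditions: camphorsulfonic acid (cat.), toluene, reflux (Dean–Stark); crystallisation from petroleum ether at −20 °C, mother liquor re-equilibrated with the same acid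
Reagents that add atoms: none
Why: Acid-catalysed acetalisation of the lactol gives both acetal epimers, which interconvert under the acid while the (5R) epimer crystallises (crystallisation-induced diastereomer transformation), so this stereocentre is set by (−)-menthol and the crystal lattice.

Step 6
Reactants: 8 (5R)-5-(l-menthyloxy)furan-2(5H)-one
Product: 10 (5R)-3-bromo-5-(l-menthyloxy)furan-2(5H)-one, via trans-3,4-dibromolactone 9 (not isolated)
Conditions: Br2, CH2Cl2, 0 °C to rt; then Et3N, 0 °C
Reagents that add atoms: bromine, BrBr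
Why: Anti addition of bromine to the enoate followed by E1cB loss of HBr through the acidic α-hydrogen (bromination–elimination) should give the α-bromobutenolide with the acetal centre untouched.

Step 7
Reactants: 4 4-(chloromethyl)-2-methoxy-1-(triisopropylsilyloxy)benzene; 10 (5R)-3-bromo-5-(l-menthyloxy)furan-2(5H)-one
Product: 12 (5R)-3-[3-methoxy-4-(triisopropylsilyloxy)benzyl]-5-(l-menthyloxy)furan-2(5H)-one, via benzylzinc chloride 11 (not isolated)
Conditions: 4, Zn dust, LiCl, THF, 25 °C; then 10, Pd(OAc)2 (2 mol%), SPhos (4 mol%), THF, 25 °C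
Reagents that add atoms: none
Why: LiCl-promoted zinc insertion into the benzylic chloride gives a benzylzinc reagent that tolerates the lactone, and Negishi coupling (oxidative addition of zerovalent palladium into the C(sp2)–Br bond, transmetalation, reductive elimination) forms the C2–CH2Ar bond under neutral conditions that leave the acetal centre alone.

Step 8
Reactants: 2 3-methoxy-4-(triisopropylsilyloxy)benzaldehyde
Product: 13 (E)-3-methoxy-4-(triisopropylsilyloxy)benzaldehyde oxime
Conditions: NH2OH·HCl, NaOAc, EtOH/H2O, rt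
Reagents that add atoms: hydroxylamine hydrochloride, Cl.NO
Why: Condensation of the aldehyde with hydroxylamine (oxime formation) should give the E-aldoxime under acetate buffering that spares the silyl ether.

Step 9
Reactants: 13 (E)-3-methoxy-4-(triisopropylsilyloxy)benzaldehyde oxime
Product: 14 (Z)-N-hydroxy-3-methoxy-4-(triisopropylsilyloxy)benzimidoyl chloride
Conditions: NCS, DMF, rt
Reagents that add atoms: N-chlorosuccinimide, O=C1CCC(=O)N1Cl
Why: Chlorination of the aldoxime C–H with NCS in DMF is the standard preparation of hydroximoyl chlorides, the storable precursors of nitrile oxides.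

Step 10
Reactants: 12 (5R)-3-[3-methoxy-4-(triisopropylsilyloxy)benzyl]-5-(l-menthyloxy)furan-2(5H)-one; 14 (Z)-N-hydroxy-3-methoxy-4-(triisopropylsilyloxy)benzimidoyl chloride
Product: 16 cis-fused isoxazoline–lactone cycloadduct (2S,3R,4R in target numbering), via nitrile oxide 15 (not isolated)
Conditions: 14 (2.5 equiv), Et3N (syringe pump, 16 h), CH2Cl2, 40 °C
Reagents that add atoms: none
Why: Triethylamine removes HCl from 14 and frees nitrile oxide 15, which adds across the C2=C3 bond of 12 in a concerted suprafacial [3+2] (Huisgen) cycloaddition that makes C3–C7 and C2–O in one event. The closest known reaction type is the addition of aryl nitrile oxides to 5-alkoxy-2(5H)-furanones bearing a chiral acetal, here carrying an extra α-substituent. The isoxazoline ring closes in the cycloaddition itself as a five-membered ring (π4s+π2s), cis-fused to the lactone. C2 and C3 are the new stereocentres: their cis relationship follows from suprafacial addition, and their absolute configuration from attack on the face opposite the C4 menthyloxy group. Two selectivities are required: the dipole oxygen must end on C2, which the benzyl group should ensure by making C2 the fully substituted alkene carbon so that the aryl-bearing dipole carbon bonds to the less hindered C3 as in other trisubstituted alkenes, and only one π-face may react, which the acetal substituent next to C3 should ensure. Slow release of the dipole keeps furoxan formation behind the slower addition to the trisubstituted alkene.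

Step 11
Reactants: 16 cis-fused isoxazoline–lactone cycloadduct
Product: 17 cis-fused isoxazoline–lactol (C4 hydroxyl, anomer mixture)
Conditions: TFA/H2O (9:1), rt
Reagents that add atoms: water, O
Why: Acid-catalysed hydrolysis of the cyclic acyloxy acetal (ring opening to the menthyl-stabilised oxocarbenium ion, hydration, loss of menthol, reclosure) releases the auxiliary, while the isoxazoline, the aryl triisopropylsilyl ethers and the two ring-fusion centres should be inert to aqueous acid.

Step 12
Reactants: 17 cis-fused isoxazoline–lactol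
Product: 19 cis-fused isoxazoline–lactone with C4 methylene (2S,3S in target numbering), via sodium hydroxy carboxylate 18 (not isolated)
Conditions: NaBH4, THF/EtOH, 0 °C; then 1 M HCl to pH 2, rt
Reagents that add atoms: none
Why: The lactol is a masked aldehyde acid, so borohydride reduces its open form to the γ-hydroxy carboxylate without touching the C=N bond, and acidification relactonises onto C1 (pseudo-acid reduction), turning the acetal carbon into the C4 methylene while the cis ring fusion holds C3.

Step 13
Reactants: 19 cis-fused isoxazoline–lactone with C4 methylene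
Product: 21 (3S,4S)-3-hydroxy-3-[3-methoxy-4-(triisopropylsilyloxy)benzyl]-4-[3-methoxy-4-(triisopropylsilyloxy)benzoyl]oxolan-2-one, via hydroxy imine 20 (not isolated)
Conditions: Raney Ni, H2 (1 atm), B(OH)3, MeOH/H2O (5:1), rt
Reagents that add atoms: water, O
Why: Hydrogenolysis of the weak N–O bond over Raney Ni gives the β-hydroxy imine, which the boric acid buffer hydrolyses to the ketone faster than it is reduced (reductive isoxazoline ring opening), so the C2 oxygen stays in place with retention and the mildly acidic medium avoids retro-aldol cleavage and epimerisation at C3.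

Step 14
Reactants: 21 (3S,4S)-3-hydroxy-3-[3-methoxy-4-(triisopropylsilyloxy)benzyl]-4-[3-methoxy-4-(triisopropylsilyloxy)benzoyl]oxolan-2-one
Product: 22 (3S,4R)-3-hydroxy-4-{(R)-hydroxy[3-methoxy-4-(triisopropylsilyloxy)phenyl]methyl}-3-[3-methoxy-4-(triisopropylsilyloxy)benzyl]oxolan-2-one
Conditions: RuCl[(R,R)-TsDPEN](p-cymene) (5 mol%), HCO2H/Et3N (5:2), DMF, 40 °C
Reagents that add atoms: none
Why: Noyori-type asymmetric transfer hydrogenation delivers hydride and proton from the Ru–H/N–H pair to one face of the aryl ketone, the (R,R) ligand giving the (R)-carbinol of aryl alkyl ketones through the arene CH–π contact, so C7 is set by the catalyst while the acidic formate medium suppresses enolisation toward C3 and β-elimination of the lactone oxygen.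

Step 15
Reactants: 22 (3S,4R)-3-hydroxy-4-{(R)-hydroxy[3-methoxy-4-(triisopropylsilyloxy)phenyl]methyl}-3-[3-methoxy-4-(triisopropylsilyloxy)benzyl]oxolan-2-one
Product: 23 (3S,4R)-3-hydroxy-4-[(R)-hydroxy(4-hydroxy-3-methoxyphenyl)methyl]-3-(4-hydroxy-3-methoxybenzyl)oxolan-2-one (CNP0352022.1)
Conditions: TBAF, AcOH, THF, 0 °C
Reagents that add atoms: none
Why: Fluoride cleaves the two aryl Si–O bonds (desilylation) and the acetic acid buffer protonates the phenoxides at once, which should prevent base-induced translactonisation onto the C7 hydroxyl, retro-aldol cleavage and quinone methide formation.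

**Compound list**

1 | vanillin (4-hydroxy-3-methoxybenzaldehyde) | COc1cc(C=O)ccc1O | starting material
2 | 3-methoxy-4-(triisopropylsilyloxy)benzaldehyde | COc1cc(C=O)ccc1O[Si](C(C)C)(C(C)C)C(C)C | intermediate
3 | [3-methoxy-4-(triisopropylsilyloxy)phenyl]methanol | COc1cc(CO)ccc1O[Si](C(C)C)(C(C)C)C(C)C | intermediate
4 | 4-(chloromethyl)-2-methoxy-1-(triisopropylsilyloxy)benzene | COc1cc(CCl)ccc1O[Si](C(C)C)(C(C)C)C(C)C | intermediate
5 | furfural | O=Cc1ccco1 | starting material
6 | 5-hydroxyfuran-2(5H)-one (racemic lactol) | OC1OC(=O)C=C1 | intermediate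
7 | (−)-menthol, (1R,2S,5R)-2-isopropyl-5-methylcyclohexanol | CC(C)[C@@H]1CC[C@@H](C)C[C@H]1O | starting material
8 | (5R)-5-(l-menthyloxy)furan-2(5H)-one, menthyl = (1R,2S,5R) | CC(C)[C@@H]1CC[C@@H](C)C[C@H]1O[C@@H]1OC(=O)C=C1 | intermediate
9 | (3S,4S,5R)-3,4-dibromo-5-(l-menthyloxy)oxolan-2-one, the trans-dibromide expected with the C4 bromine anti to the menthyloxy group (formed in situ) | CC(C)[C@@H]1CC[C@@H](C)C[C@H]1O[C@@H]1OC(=O)[C@H](Br)[C@H]1Br | intermediate
10 | (5R)-3-bromo-5-(l-menthyloxy)furan-2(5H)-one | CC(C)[C@@H]1CC[C@@H](C)C[C@H]1O[C@@H]1OC(=O)C(Br)=C1 | intermediate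
11 | [3-methoxy-4-(triisopropylsilyloxy)benzyl]zinc chloride (THF solution with LiCl, formed in situ) | COc1cc(C[Zn]Cl)ccc1O[Si](C(C)C)(C(C)C)C(C)C | intermediate
12 | (5R)-3-[3-methoxy-4-(triisopropylsilyloxy)benzyl]-5-(l-menthyloxy)furan-2(5H)-one | CC(C)[C@@H]1CC[C@@H](C)C[C@H]1O[C@@H]1OC(=O)C(Cc2ccc(O[Si](C(C)C)(C(C)C)C(C)C)c(OC)c2)=C1 | intermediate
13 | (E)-3-methoxy-4-(triisopropylsilyloxy)benzaldehyde oxime | COc1cc(/C=N/O)ccc1O[Si](C(C)C)(C(C)C)C(C)C | intermediate
14 | (Z)-N-hydroxy-3-methoxy-4-(triisopropylsilyloxy)benzimidoyl chloride | COc1cc(/C(Cl)=N/O)ccc1O[Si](C(C)C)(C(C)C)C(C)C | intermediate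
15 | 3-methoxy-4-(triisopropylsilyloxy)benzonitrile oxide (formed in situ) | COc1cc(C#[N+][O-])ccc1O[Si](C(C)C)(C(C)C)C(C)C | intermediate
16 | cycloadduct: 3-aryl-6a-benzyl-4-(l-menthyloxy)-3a,4-dihydrofuro[3,4-d]isoxazol-6(6aH)-one, cis-fused, isoxazoline oxygen on C2 and C7 on C3 both anti to the menthyloxy group; 2S,3R,4R in target numbering; aryl = 3-methoxy-4-(triisopropylsilyloxy)phenyl, benzyl ring substituted likewise | COc1cc(C[C@]23ON=C(c4ccc(O[Si](C(C)C)(C(C)C)C(C)C)c(OC)c4)[C@H]2[C@H](O[C@@H]5C[C@H](C)CC[C@H]5C(C)C)OC3=O)ccc1O[Si](C(C)C)(C(C)C)C(C)C | intermediate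
17 | lactol: the same cis-fused bicycle with hydroxyl in place of menthyloxy on C4 (anomer mixture; 2S,3R in target numbering) | COc1cc(C[C@]23ON=C(c4ccc(O[Si](C(C)C)(C(C)C)C(C)C)c(OC)c4)[C@H]2C(O)OC3=O)ccc1O[Si](C(C)C)(C(C)C)C(C)C | intermediate
18 | sodium (4S,5S)-5-benzyl-4-(hydroxymethyl)-3-aryl-4,5-dihydroisoxazole-5-carboxylate, aryl and benzyl rings as in 16 (formed in situ) | COc1cc(C[C@]2(C(=O)[O-])ON=C(c3ccc(O[Si](C(C)C)(C(C)C)C(C)C)c(OC)c3)[C@H]2CO)ccc1O[Si](C(C)C)(C(C)C)C(C)C.[Na+] | intermediate
19 | lactone: 3-aryl-6a-benzyl-3a,4-dihydrofuro[3,4-d]isoxazol-6(6aH)-one, cis-fused (2S,3S in target numbering), aryl and benzyl rings as in 16 | COc1cc(C[C@]23ON=C(c4ccc(O[Si](C(C)C)(C(C)C)C(C)C)c(OC)c4)[C@H]2COC3=O)ccc1O[Si](C(C)C)(C(C)C)C(C)C | intermediate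
20 | (3S,4S)-3-hydroxy-3-[3-methoxy-4-(triisopropylsilyloxy)benzyl]-4-{imino[3-methoxy-4-(triisopropylsilyloxy)phenyl]methyl}oxolan-2-one (formed in situ) | COc1cc(C[C@@]2(O)C(=O)OC[C@@H]2C(=N)c2ccc(O[Si](C(C)C)(C(C)C)C(C)C)c(OC)c2)ccc1O[Si](C(C)C)(C(C)C)C(C)C | intermediate
21 | (3S,4S)-3-hydroxy-3-[3-methoxy-4-(triisopropylsilyloxy)benzyl]-4-[3-methoxy-4-(triisopropylsilyloxy)benzoyl]oxolan-2-one | COc1cc(C[C@@]2(O)C(=O)OC[C@@H]2C(=O)c2ccc(O[Si](C(C)C)(C(C)C)C(C)C)c(OC)c2)ccc1O[Si](C(C)C)(C(C)C)C(C)C | intermediate
22 | (3S,4R)-3-hydroxy-4-{(R)-hydroxy[3-methoxy-4-(triisopropylsilyloxy)phenyl]methyl}-3-[3-methoxy-4-(triisopropylsilyloxy)benzyl]oxolan-2-one | COc1cc(C[C@@]2(O)C(=O)OC[C@@H]2[C@@H](O)c2ccc(O[Si](C(C)C)(C(C)C)C(C)C)c(OC)c2)ccc1O[Si](C(C)C)(C(C)C)C(C)C | intermediate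
23 | (3S,4R)-3-hydroxy-4-[(R)-hydroxy(4-hydroxy-3-methoxyphenyl)methyl]-3-(4-hydroxy-3-methoxybenzyl)oxolan-2-one (CNP0352022.1) | COc1cc(C[C@@]2(O)C(=O)OC[C@@H]2[C@@H](O)c2ccc(O)c(OC)c2)ccc1O | target

**Step count and risks**

Total steps: 15. Longest linear sequence: 10 steps (5 → 6 → 8 → 10 → 12 → 16 → 17 → 19 → 21 → 22 → 23; the branch 1 → 2 → 3 → 4 → 12 and onward is equally long).

Steps most likely to fail:

1. Step 10. The trisubstituted C2=C3 bond may react so slowly that the dipole dimerises to the furoxan, or the dipole oxygen may bond to C3 instead of C2. The fallback sets out from 8 and comes back to the route at 21; it makes the C3–C7 bond by conjugate addition instead.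
   - Aldehyde 2 is condensed with propane-1,3-dithiol (BF3·OEt2, CH2Cl2) to the aryl dithiane F1.
   - Its 2-lithio derivative (n-BuLi, THF, −78 °C) should add to butenolide 8 anti to the menthyloxy group. The lactone enolate is oxidised in the same flask with 2-(phenylsulfonyl)-3-phenyloxaziridine to the hydroxy lactone F2, whose C2 configuration is of no consequence.
   - Double deprotonation of F2 (LiN(iPr)2, 2.2 equiv, THF/DMPU, −78 °C) and C-alkylation of the enediolate with chloride 4 should occur anti to the dithianyl group. This gives the benzylated carbinol F3 with benzyl trans and hydroxyl cis to the C3 substituent, as in the target.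
   - Acid hydrolysis (TFA/H2O) gives lactol F4. Borohydride reduction through the sodium hydroxy carboxylate F5 and acidic work-up, as in steps 11 and 12, give the dithianyl lactone F6.
   - Alkylative dithiane hydrolysis (MeI, CaCO3, MeCN/H2O) unmasks ketone 21.

2. Step 12. The open aldehyde–carboxylate form may lose the isoxazoline oxygen by base-induced β-elimination, or epimerise at C3, before it is reduced. The fallback sets out from 17 and comes back at 19; it bypasses the free aldehyde by a radical route. Lactol 17 is converted with SOCl2 (cat. DMF, CH2Cl2) into the chloro lactone F7 (the pseudo-acid chloride). The C–Cl bond is then reduced with Bu3SnH and AIBN in toluene at 80 °C, which should give 19 under neutral conditions.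

3. Step 14. Catalyst control may be eroded on this hindered, α-branched ketone (slow turnover or a substrate bias toward the wrong face), and prolonged exposure may allow enolisation toward C3. The fallback sets out from 21 and comes back at 22; it uses substrate control by an Evans–Saksena reduction (Me4NBH(OAc)3, MeCN/AcOH, −30 °C). Boron bound to the C2 hydroxyl delivers hydride intramolecularly through a chair in which the benzyl group is equatorial. This should give the 1,3-anti diol along the ArCH2–C2–C3–C7–Ar chain, which is 22. No new compound is made on this path (entered below as F0).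

**Further compounds**

F1 | step 10 | aryl dithiane: 2-[3-methoxy-4-(triisopropylsilyloxy)phenyl]-1,3-dithiane | COc1cc(C2SCCCS2)ccc1O[Si](C(C)C)(C(C)C)C(C)C
F2 | step 10 | hydroxy lactone: (5R)-menthyloxy lactone with the 2-aryl-1,3-dithian-2-yl group on C3 anti to the menthyloxy group and a C2 hydroxyl trans to it | CC(C)[C@@H]1CC[C@@H](C)C[C@H]1O[C@@H]1OC(=O)[C@H](O)[C@H]1C1(SCCCS1)c1ccc(O[Si](C(C)C)(C(C)C)C(C)C)c(OC)c1
F3 | step 10 | benzylated carbinol: as F2 with C2 bearing hydroxyl (cis to the dithianyl group) and the silylated benzyl group (trans to it) | CC(C)[C@@H]1CC[C@@H](C)C[C@H]1O[C@@H]1OC(=O)[C@](O)(Cc2ccc(O[Si](C(C)C)(C(C)C)C(C)C)c(OC)c2)[C@H]1C1(SCCCS1)c1ccc(O[Si](C(C)C)(C(C)C)C(C)C)c(OC)c1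
F4 | step 10 | lactol from F3 (C4 hydroxyl, anomer mixture) | OC1OC(=O)[C@](O)(Cc2ccc(O[Si](C(C)C)(C(C)C)C(C)C)c(OC)c2)[C@H]1C1(SCCCS1)c1ccc(O[Si](C(C)C)(C(C)C)C(C)C)c(OC)c1
F5 | step 10 | sodium hydroxy carboxylate from F4 (formed in situ) | [Na+].[O-]C(=O)[C@](O)(Cc1ccc(O[Si](C(C)C)(C(C)C)C(C)C)c(OC)c1)[C@H](CO)C1(SCCCS1)c1ccc(O[Si](C(C)C)(C(C)C)C(C)C)c(OC)c1
F6 | step 10 | dithianyl lactone: C4-methylene lactone with C2 hydroxyl and benzyl, dithiane still on C3 | C1OC(=O)[C@](O)(Cc2ccc(O[Si](C(C)C)(C(C)C)C(C)C)c(OC)c2)[C@H]1C1(SCCCS1)c1ccc(O[Si](C(C)C)(C(C)C)C(C)C)c(OC)c1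
F7 | step 12 | chloro lactone: cis-fused isoxazoline–lactone with chlorine on C4 (anomer mixture) | COc1cc(C[C@]23ON=C(c4ccc(O[Si](C(C)C)(C(C)C)C(C)C)c(OC)c4)[C@H]2C(Cl)OC3=O)ccc1O[Si](C(C)C)(C(C)C)C(C)C
F0 | step 14 | none | none
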